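**Retrosynthetic overview**

1. Glabrol ⇒ its bis-TIPS ether (fluoride deprotection last) ⇒ an (S)-3-aryl-3-aryloxypropanoic acid by cutting C4–C4a (intramolecular Friedel–Crafts acylation). The plan rests on C4 being an aryl ketone carbon bonded to C4a of ring A, a carbon ortho to O1 and para to O7, while the other carbon ortho to O1 (C8) is blocked by prenyl.
2. Acid ⇒ (S)-1-arylallyl aryl ether (vinyl → CH2CO2H by hydroboration–oxidation, then alcohol oxidation) ⇒ O1–C2 bond and the C2 stereocentre by iridium-catalysed asymmetric allylic etherification of a ring A phenoxide with a ring B cinnamyl carbonate.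
3. Ring A phenol ⇐ resorcinol (bis-MOM ether, C2 lithiation/prenylation, deprotection, monosilylation); ring B carbonate ⇐ 4-hydroxybenzaldehyde (ortho C-prenylation, silylation, Wittig, reduction, carbonate formation).
4. Ring order: rings A and B come from the aromatic starting materials; ring C is the only ring built, in the key step.

Key step: step 13

Abbreviations: prenyl = 3-methylbut-2-en-1-yl; TIPS = triisopropylsilyl; MOM = methoxymethyl.

Assumption: the (Sa,S,S)-phosphoramidite is taken to give the S ether in step 10, by analogy with the usual facial preference of this catalyst family with O- and N-nucleophiles; the sense is to be verified on the product of step 10 and the enantiomeric ligand used if it proves opposite.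

**Route**

Step 1
Reactants: 1 resorcinol
Product: 2 1,3-bis(methoxymethoxy)benzene
Conditions: MOMCl (2.5 equiv), i-Pr2NEt (3 equiv), CH2Cl2, 0 °C → rt
Reagents that add atoms: chloromethyl methyl ether (MOMCl), COCCl
Why: Williamson-type O-alkylation of both phenolic oxygens by the reactive α-chloro ether under amine base should give the bis-MOM ether, whose two acetal oxygens will direct lithiation to C2.

Step 2
Reactants: 2 1,3-bis(methoxymethoxy)benzene; 3 prenyl bromide (1-bromo-3-methylbut-2-ene)
Product: 5 1,3-bis(methoxymethoxy)-2-prenylbenzene, via aryllithium 4 (not isolated)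
Conditions: n-BuLi (1.1 equiv), TMEDA, THF, 0 °C; then 3, −78 °C → rt
Reagents that add atoms: none
Why: Directed ortho-metalation, in which the two MOM oxygens cooperatively chelate lithium so that deprotonation occurs only at C2 between them, followed by SN2 alkylation of the aryllithium at the primary carbon of the allylic bromide.

Step 3
Reactants: 5 1,3-bis(methoxymethoxy)-2-prenylbenzene
Product: 6 2-prenylbenzene-1,3-diol (2-prenylresorcinol)
Conditions: conc. HCl (cat.), MeOH, 40 °C
Reagents that add atoms: none
Why: Acid-catalysed acetal exchange with methanol removes both MOM groups as dimethoxymethane, and the low acid strength and temperature should keep the prenyl alkene from adding the neighbouring hydroxyl to form a chroman.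

Step 4
Reactants: 6 2-prenylresorcinol
Product: 7 2-prenyl-3-(triisopropylsilyloxy)phenol
Conditions: TIPSCl (1.0 equiv), imidazole (2.2 equiv), DMF, 0 °C → rt; recovered 6 resubmitted
Reagents that add atoms: triisopropylsilyl chloride (TIPSCl), CC(C)[Si](Cl)(C(C)C)C(C)C
Why: Imidazole-mediated silylation of a phenol; the diol is symmetrical, so one equivalent of TIPSCl can give only one mono-ether, in a statistical process from which unreacted diol is recovered.

Step 5
Reactants: 8 4-hydroxybenzaldehyde; 3 prenyl bromide
Product: 10 4-hydroxy-3-prenylbenzaldehyde, via potassium phenoxide 9 (not isolated)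
Conditions: KOH, H2O, rt; then aq. HCl to pH 5
Reagents that add atoms: none
Why: Ortho C-alkylation of an ambident phenoxide, favoured in water where the oxygen is strongly solvated, so that the allylic bromide is attacked by the ring carbon ortho to oxygen (para is blocked by the formyl group) and the dienone tautomerises back to the phenol.

Step 6
Reactants: 10 4-hydroxy-3-prenylbenzaldehyde
Product: 11 3-prenyl-4-(triisopropylsilyloxy)benzaldehyde
Conditions: TIPSCl (1.2 equiv), imidazole (2.5 equiv), DMF, rt
Reagents that add atoms: triisopropylsilyl chloride (TIPSCl), CC(C)[Si](Cl)(C(C)C)C(C)C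
Why: Standard silylation of the phenol masks the acidic OH before the ylide, hydride and phenoxide steps.

Step 7
Reactants: 11 3-prenyl-4-(triisopropylsilyloxy)benzaldehyde
Product: 12 ethyl (E)-3-[3-prenyl-4-(triisopropylsilyloxy)phenyl]prop-2-enoate
Conditions: Ph3P=CHCO2Et (1.3 equiv), toluene, 80 °C
Reagents that add atoms: ethyl (triphenylphosphoranylidene)acetate, CCOC(=O)C=P(c1ccccc1)(c1ccccc1)c1ccccc1
Why: Wittig olefination with a stabilised ylide, which should deliver the E-enoate.

Step 8
Reactants: 12 ethyl (E)-3-[3-prenyl-4-(triisopropylsilyloxy)phenyl]prop-2-enoate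
Product: 13 (E)-3-[3-prenyl-4-(triisopropylsilyloxy)phenyl]prop-2-en-1-ol
Conditions: i-Bu2AlH (2.5 equiv), CH2Cl2, −78 °C; aq. potassium sodium tartrate
Reagents that add atoms: none
Why: i-Bu2AlH reduces the conjugated ester by two 1,2-hydride additions to the allylic alcohol without touching the alkene geometry or the aryl silyl ether.

Step 9
Reactants: 13 (E)-3-[3-prenyl-4-(triisopropylsilyloxy)phenyl]prop-2-en-1-ol
Product: 14 methyl (E)-3-[3-prenyl-4-(triisopropylsilyloxy)phenyl]prop-2-en-1-yl carbonate
Conditions: ClCO2Me (1.5 equiv), pyridine, CH2Cl2, 0 °C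
Reagents that add atoms: methyl chloroformate, COC(=O)Cl
Why: Acylation of the primary allylic alcohol with the chloroformate installs the methyl carbonate leaving group needed for ionisation by iridium.

Step 10
Reactants: 7 2-prenyl-3-(triisopropylsilyloxy)phenol; 14 methyl (E)-3-[3-prenyl-4-(triisopropylsilyloxy)phenyl]prop-2-en-1-yl carbonate
Product: 16 (S)-1-[3-prenyl-4-(triisopropylsilyloxy)phenyl]prop-2-en-1-yl 2-prenyl-3-(triisopropylsilyloxy)phenyl ether, via lithium phenoxide 15 (not isolated)
Conditions: 7, n-BuLi (1.0 equiv), THF, 0 °C; then [Ir(cod)Cl]2 (2 mol%), (Sa,S,S)-O,O'-(1,1'-binaphthyl-2,2'-diyl) N,N-bis(1-phenylethyl)phosphoramidite (4 mol%, preactivated with n-PrNH2), 14 (1.2 equiv), THF, rt → 50 °C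
Reagents that add atoms: none
Why: Iridium-catalysed asymmetric allylic etherification, in which the cyclometalated iridium–phosphoramidite complex ionises the carbonate to an allyl complex and the phenoxide attacks its aryl-bearing terminus (branched selectivity) on the face left open by the (Sa,S,S)-ligand, which forms the O1–C2 bond and sets C2 as S.

Step 11
Reactants: 16 (S)-1-[3-prenyl-4-(triisopropylsilyloxy)phenyl]prop-2-en-1-yl 2-prenyl-3-(triisopropylsilyloxy)phenyl ether
Product: 18 (S)-3-[2-prenyl-3-(triisopropylsilyloxy)phenoxy]-3-[3-prenyl-4-(triisopropylsilyloxy)phenyl]propan-1-ol, via alkylborane 17 (not isolated)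
Conditions: 9-borabicyclo[3.3.1]nonane (9-BBN, 1.3 equiv), THF, 0 °C → rt; then NaOH (aq), H2O2, 0 °C
Reagents that add atoms: hydrogen peroxide, OO
Why: Hydroboration–oxidation, in which the bulky 9-BBN should add only to the monosubstituted vinyl group with boron at the terminal carbon, leaving both trisubstituted prenyl alkenes, and alkaline peroxide then replaces boron by OH with no change at C2.

Step 12
Reactants: 18 (S)-3-[2-prenyl-3-(triisopropylsilyloxy)phenoxy]-3-[3-prenyl-4-(triisopropylsilyloxy)phenyl]propan-1-ol
Product: 20 (S)-3-[2-prenyl-3-(triisopropylsilyloxy)phenoxy]-3-[3-prenyl-4-(triisopropylsilyloxy)phenyl]propanoic acid, via aldehyde 19 (not isolated)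
Conditions: TEMPO (2,2,6,6-tetramethylpiperidin-1-oxyl, 0.2 equiv), PhI(OAc)2 (2.5 equiv), MeCN/H2O 1:1, rt
Reagents that add atoms: water, O
Why: TEMPO-catalysed oxidation with PhI(OAc)2 in wet acetonitrile takes the primary alcohol through the aldehyde and its hydrate to the acid under weakly acidic conditions, which should spare the silyl ethers and trisubstituted alkenes and give little enolisation of the β-aryloxy aldehyde towards loss of the phenol.

Step 13
Reactants: 20 (S)-3-[2-prenyl-3-(triisopropylsilyloxy)phenoxy]-3-[3-prenyl-4-(triisopropylsilyloxy)phenyl]propanoic acid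
Product: 22 (S)-8-prenyl-2-[3-prenyl-4-(triisopropylsilyloxy)phenyl]-7-(triisopropylsilyloxy)chroman-4-one, via acid chloride 21 (not isolated)
Conditions: 1-chloro-N,N,2-trimethylprop-1-en-1-amine (1.2 equiv), CH2Cl2, 0 °C → rt; then 2,6-di-tert-butyl-4-methylpyridine (1.5 equiv), SnCl4 (2.2 equiv), CH2Cl2 (0.01 M), −78 → −40 °C; aq. NaHCO3
Reagents that add atoms: none
Why: The chloroenamine turns the acid into acyl chloride 21 without liberating acid, SnCl4 (a promoter that is not consumed) then polarises the C–Cl bond, C4a of ring A attacks the acyl carbon, and the arenium ion gives up its proton to the hindered pyridine to leave the aryl ketone. The closest known reaction type is the intramolecular Friedel–Crafts acylation that closes 3-aryloxypropanoic acids to chroman-4-ones. Ring C, the only ring formed, closes as a six-membered ring by 6-exo-trig attack of the arene on the activated carbonyl, with the C4a–C8a bond of ring A becoming a ring C bond. No stereocentre is created; C2 from step 10 is carried through, and it survives only if acylation is faster than Lewis acid ionisation of the benzylic C2–O1 bond, which is the reason for the low temperature, the mild Lewis acid and the neutral preparation of 21. Regioselectivity is fixed by the substrate, since C4a is the only unsubstituted carbon ortho to O1 (C8 carries prenyl), is also para to the C7 silyloxy donor, and is the only ring A carbon the three-atom tether can reach. Chemoselectivity over protonation of the prenyl alkenes, silyl ether loss and intermolecular acylation should be secured by trapping the HCl with 2,6-di-tert-butyl-4-methylpyridine, which is too hindered to bind SnCl4, by the excess SnCl4 that compensates for binding to the amide by-product, and by high dilution.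

Step 14
Reactants: 22 (S)-8-prenyl-2-[3-prenyl-4-(triisopropylsilyloxy)phenyl]-7-(triisopropylsilyloxy)chroman-4-one
Product: 23 (S)-glabrol, (2S)-7-hydroxy-2-(4-hydroxy-3-prenylphenyl)-8-prenylchroman-4-one
Conditions: HF·pyridine (excess), pyridine, THF, 0 °C → rt
Reagents that add atoms: none
Why: Fluoride-induced Si–O cleavage driven by the strong Si–F bond; the pyridine-buffered HF reagent releases the phenols in protonated form, so no phenoxide is present to open ring C by retro-oxa-Michael reaction (the racemisation path of 4'-hydroxyflavanones), and it should be too weak an acid to add the phenols to the prenyl alkenes.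

**Compound list**

1 | resorcinol | Oc1cccc(O)c1 | starting material
2 | 1,3-bis(methoxymethoxy)benzene | COCOc1cccc(OCOC)c1 | intermediate
3 | prenyl bromide (1-bromo-3-methylbut-2-ene) | CC(C)=CCBr | starting material
4 | [2,6-bis(methoxymethoxy)phenyl]lithium (not isolated) | [Li]c1c(OCOC)cccc1OCOC | intermediate
5 | 1,3-bis(methoxymethoxy)-2-prenylbenzene | COCOc1cccc(OCOC)c1CC=C(C)C | intermediate
6 | 2-prenylbenzene-1,3-diol | CC(C)=CCc1c(O)cccc1O | intermediate
7 | 2-prenyl-3-(triisopropylsilyloxy)phenol | CC(C)=CCc1c(O)cccc1O[Si](C(C)C)(C(C)C)C(C)C | intermediate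
8 | 4-hydroxybenzaldehyde | O=Cc1ccc(O)cc1 | starting material
9 | potassium 4-formylphenoxide (not isolated) | O=Cc1ccc([O-])cc1.[K+] | intermediate
10 | 4-hydroxy-3-prenylbenzaldehyde | CC(C)=CCc1cc(C=O)ccc1O | intermediate
11 | 3-prenyl-4-(triisopropylsilyloxy)benzaldehyde | CC(C)=CCc1cc(C=O)ccc1O[Si](C(C)C)(C(C)C)C(C)C | intermediate
12 | ethyl (E)-3-[3-prenyl-4-(triisopropylsilyloxy)phenyl]prop-2-enoate | CCOC(=O)/C=C/c1ccc(O[Si](C(C)C)(C(C)C)C(C)C)c(CC=C(C)C)c1 | intermediate
13 | (E)-3-[3-prenyl-4-(triisopropylsilyloxy)phenyl]prop-2-en-1-ol | OC/C=C/c1ccc(O[Si](C(C)C)(C(C)C)C(C)C)c(CC=C(C)C)c1 | intermediate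
14 | methyl (E)-3-[3-prenyl-4-(triisopropylsilyloxy)phenyl]prop-2-en-1-yl carbonate | COC(=O)OC/C=C/c1ccc(O[Si](C(C)C)(C(C)C)C(C)C)c(CC=C(C)C)c1 | intermediate
15 | lithium 2-prenyl-3-(triisopropylsilyloxy)phenoxide (not isolated) | CC(C)=CCc1c([O-])cccc1O[Si](C(C)C)(C(C)C)C(C)C.[Li+] | intermediate
16 | (S)-1-[3-prenyl-4-(triisopropylsilyloxy)phenyl]prop-2-en-1-yl 2-prenyl-3-(triisopropylsilyloxy)phenyl ether | CC(C)=CCc1cc([C@@H](Oc2cccc(O[Si](C(C)C)(C(C)C)C(C)C)c2CC=C(C)C)C=C)ccc1O[Si](C(C)C)(C(C)C)C(C)C | intermediate
17 | B-alkyl-9-borabicyclo[3.3.1]nonane from 16, boron on the terminal carbon (not isolated) | CC(C)=CCc1cc([C@@H](Oc2cccc(O[Si](C(C)C)(C(C)C)C(C)C)c2CC=C(C)C)CCB2C3CCCC2CCC3)ccc1O[Si](C(C)C)(C(C)C)C(C)C | intermediate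
18 | (S)-3-[2-prenyl-3-(triisopropylsilyloxy)phenoxy]-3-[3-prenyl-4-(triisopropylsilyloxy)phenyl]propan-1-ol | CC(C)=CCc1cc([C@@H](Oc2cccc(O[Si](C(C)C)(C(C)C)C(C)C)c2CC=C(C)C)CCO)ccc1O[Si](C(C)C)(C(C)C)C(C)C | intermediate
19 | (S)-3-[2-prenyl-3-(triisopropylsilyloxy)phenoxy]-3-[3-prenyl-4-(triisopropylsilyloxy)phenyl]propanal (not isolated) | CC(C)=CCc1cc([C@@H](Oc2cccc(O[Si](C(C)C)(C(C)C)C(C)C)c2CC=C(C)C)CC=O)ccc1O[Si](C(C)C)(C(C)C)C(C)C | intermediate
20 | (S)-3-[2-prenyl-3-(triisopropylsilyloxy)phenoxy]-3-[3-prenyl-4-(triisopropylsilyloxy)phenyl]propanoic acid | CC(C)=CCc1cc([C@@H](Oc2cccc(O[Si](C(C)C)(C(C)C)C(C)C)c2CC=C(C)C)CC(=O)O)ccc1O[Si](C(C)C)(C(C)C)C(C)C | intermediate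
21 | (S)-3-[2-prenyl-3-(triisopropylsilyloxy)phenoxy]-3-[3-prenyl-4-(triisopropylsilyloxy)phenyl]propanoyl chloride (not isolated) | CC(C)=CCc1cc([C@@H](Oc2cccc(O[Si](C(C)C)(C(C)C)C(C)C)c2CC=C(C)C)CC(=O)Cl)ccc1O[Si](C(C)C)(C(C)C)C(C)C | intermediate
22 | (S)-8-prenyl-2-[3-prenyl-4-(triisopropylsilyloxy)phenyl]-7-(triisopropylsilyloxy)chroman-4-one | CC(C)=CCc1cc([C@@H]2CC(=O)c3ccc(O[Si](C(C)C)(C(C)C)C(C)C)c(CC=C(C)C)c3O2)ccc1O[Si](C(C)C)(C(C)C)C(C)C | intermediate
23 | (S)-glabrol | CC(C)=CCc1cc([C@@H]2CC(=O)c3ccc(O)c(CC=C(C)C)c3O2)ccc1O | target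

**Step count**

Total: 14 steps. Longest linear sequence: 10 steps (steps 5–14, from 4-hydroxybenzaldehyde 8). The ring A branch (steps 1–4) joins at step 10.

**Steps most likely to fail**

1. Step 13 (key step). The Lewis acid may ionise the benzylic C2–O1 bond faster than C4a is acylated, which would racemise C2 or expel the ring A phenol by β-elimination. The HCl formed may also protonate the prenyl alkenes or strip a silyl group if the proton trap is not efficient enough. The fallback gives up the C4–C4a closure and the asymmetric induction, closes ring C at O1–C2 by oxa-Michael addition of a 2'-hydroxychalcone, and resolves the racemate. It sets out from prenyl bromide 3 and aldehyde 10 and comes back to the route at 23. Purchased 2,4-dihydroxyacetophenone F1 is C-prenylated at C3 with 3 in aqueous KOH, as in step 5, to give 2,4-dihydroxy-3-prenylacetophenone F2. Claisen–Schmidt condensation of F2 with 10 (60% aq. KOH, EtOH, rt) should give (E)-1-(2,4-dihydroxy-3-prenylphenyl)-3-(4-hydroxy-3-prenylphenyl)prop-2-en-1-one F3. Heating F3 with NaOAc in EtOH closes ring C by 6-endo-trig oxa-Michael addition to racemic glabrol F4. Preparative HPLC on an amylose tris(3,5-dimethylphenylcarbamate) phase then separates the enantiomers and delivers 23; the unwanted enantiomer can be re-equilibrated through F3 with base and resolved again.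

2. Step 10. The hindered ortho-substituted phenoxide and the electron-rich cinnamyl system may give poor branched-to-linear or facial selectivity. The catalyst may also re-ionise the product ether, which would erode the enantiomeric purity or isomerise it to the linear ether. The fallback makes the O1–C2 bond with inversion by Mitsunobu etherification of an enantioenriched β-hydroxy ester that is already at the acid oxidation level, so it also replaces steps 7–9, 11 and 12. It sets out from aldehyde 11 and phenol 7 and comes back at acid 20. Roskamp homologation of 11 (ethyl diazoacetate, SnCl2 cat., CH2Cl2) should give ethyl 3-oxo-3-[3-prenyl-4-(triisopropylsilyloxy)phenyl]propanoate F5. Asymmetric transfer hydrogenation (RuCl[(R,R)-TsDPEN](p-cymene), HCO2H/Et3N) is expected, by analogy with aryl ketones, to give ethyl (R)-3-hydroxy-3-[3-prenyl-4-(triisopropylsilyloxy)phenyl]propanoate F6. Mitsunobu reaction of F6 with 7 (PPh3, diisopropyl azodicarboxylate, toluene, 0 °C) should give, with inversion, ethyl (S)-3-[2-prenyl-3-(triisopropylsilyloxy)phenoxy]-3-[3-prenyl-4-(triisopropylsilyloxy)phenyl]propanoate F7. Saponification (LiOH, THF/H2O, 0 °C) then gives 20.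

3. Step 11. Hydroboration may not stay confined to the vinyl group, or boron may be delivered to the internal carbon, after which the β-aryloxy borane eliminates and the ether is lost. The alkaline peroxide work-up may also attack the aryl silyl ethers. The fallback oxidises the terminal carbon directly and sets out from ether 16, coming back at acid 20, and makes no compound outside the list (F0). An aldehyde-selective Wacker oxidation of 16 (PdCl2(PhCN)2, CuCl2, AgNO2, t-BuOH/MeNO2, O2, rt) should give aldehyde 19, which is isolated this time. Pinnick oxidation (NaClO2, NaH2PO4, excess 2-methylbut-2-ene, t-BuOH/H2O) then gives 20. The trisubstituted prenyl alkenes are expected to be inert to the palladium oxidation and to be shielded from hypochlorite by the alkene scavenger.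

**Further compounds**

F1 | step 13 | 2,4-dihydroxyacetophenone (purchased) | CC(=O)c1ccc(O)cc1O
F2 | step 13 | 1-(2,4-dihydroxy-3-prenylphenyl)ethan-1-one | CC(=O)c1ccc(O)c(CC=C(C)C)c1O
F3 | step 13 | (E)-1-(2,4-dihydroxy-3-prenylphenyl)-3-(4-hydroxy-3-prenylphenyl)prop-2-en-1-one | CC(C)=CCc1cc(/C=C/C(=O)c2ccc(O)c(CC=C(C)C)c2O)ccc1O
F4 | step 13 | racemic glabrol | CC(C)=CCc1cc(C2CC(=O)c3ccc(O)c(CC=C(C)C)c3O2)ccc1O
F5 | step 10 | ethyl 3-oxo-3-[3-prenyl-4-(triisopropylsilyloxy)phenyl]propanoate | CCOC(=O)CC(=O)c1ccc(O[Si](C(C)C)(C(C)C)C(C)C)c(CC=C(C)C)c1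
F6 | step 10 | ethyl (R)-3-hydroxy-3-[3-prenyl-4-(triisopropylsilyloxy)phenyl]propanoate | CC(C)=CCc1cc([C@H](O)CC(=O)OCC)ccc1O[Si](C(C)C)(C(C)C)C(C)C
F7 | step 10 | ethyl (S)-3-[2-prenyl-3-(triisopropylsilyloxy)phenoxy]-3-[3-prenyl-4-(triisopropylsilyloxy)phenyl]propanoate | CC(C)=CCc1cc([C@@H](Oc2cccc(O[Si](C(C)C)(C(C)C)C(C)C)c2CC=C(C)C)CC(=O)OCC)ccc1O[Si](C(C)C)(C(C)C)C(C)C
F0 | step 11 | none | none
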